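## Analysis of the target

The target is a 2-O-alkyl glycerol whose eight-carbon chain ends at C10 of a tetracyclo[6.4.0.0(2,7).0(3,6)]dodecane. This skeleton is a cyclohexane (C1, C8, C9–C12) fused in a straight line to three cyclobutanes: ring A (C1, C2, C7, C8), ring B (C2, C3, C6, C7) and ring C (C3, C4, C5, C6). These locants are used throughout unless a compound name carries its own.

There are seven stereocentres. Six are the ring-fusion CH groups C1, C2, C3, C6, C7 and C8; every fusion is cis and each ring lies anti to the one before, so the ladder is a staircase. The seventh is C10, whose chain sits on the face of the cyclohexane that carries the ladder bonds C1–C2 and C8–C7, so H-10 is cis to H-1 and H-8. Glycerol C2 is not stereogenic. The absolute configuration therefore rests only on which of the positions C10 and C11 carries the chain relative to the ring fusion.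

Rings B and C together are a bicyclo[2.2.0]hexane with roughly 55 kcal/mol of strain. This unit cleaves thermally above about 120 °C and is at risk from active metal surfaces, radicals and strong electrophiles. The 1,3-diol must be masked during ylide chemistry.

The difficulty is that the ladder has no functional group. Each bond of rings B and C has to be made against strain, with six contiguous stereocentres, and no ground-state reaction of an unstrained precursor can pay that energy.

The strategy rests on one feature: the bicyclo[2.2.0]hexane formed by rings B and C is the valence isomer of a cyclohexa-1,3-diene (C2–C3=C4–C5=C6–C7) fused to ring A. The two differ only by the C3–C6 bond.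

## Retrosynthetic reasoning

**End game, C10–chain bond.** Target 24 is traced to its benzylidene acetal 23, then to alkene 22 by removing the two hydrogens at C10 and the first chain carbon. Alkene 22 is cut at the C10=C bond into ladder ketone 16 and phosphonium salt 20 (through ylide 21). The cut is placed here because C10 is the one skeletal carbon that carries oxygen from the first ring-forming step, so the whole chain arrives in a single olefination. Salt 20 comes from bromide 19, made from the protected glycerol 17 and dibromide 18. The forward hydrogenation must deliver hydrogen to the convex face of 22, the face of H-1 and H-8.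

**Functional group level of the ladder.** Ketone 16 comes from ketal 15, and 15 from ladderene ketal 14 by saturating C4=C5. The ketal keeps the carbonyl out of the photochemistry and the reductions. The C4=C5 double bond is the remnant of the diene and costs one reduction.

**Key disconnection, C3–C6.** Ladderene 14 is opened at the rung shared by rings B and C to give cyclohexadiene ketal 13. This is the only single bond whose removal dissolves two four-membered rings at once and leaves a closed-shell, isolable isomer free of the bicyclo[2.2.0]hexane strain. Cutting C2–C3/C6–C7 or C4–C5 instead removes one ring at a time and calls for an activating group that must later be excised. In the forward direction light must close the diene in the 4π mode, with the new cyclobutene folding away from ring A.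

**Diene ring, C2–C3 and C6–C7.** Diene 13 is cut into cyclobutene ketal 10 and pyrone 11. The forward reaction is a [4+2] cycloaddition followed by decarboxylative cycloreversion. Pyrone 11 delivers the four sp2 carbons at the right oxidation level, so no adjustment is needed afterwards. Attack on the convex face of 10 gives the cis-anti-cis arrangement. Cutting ring A instead (C1–C2/C7–C8) would require a crossed photocycloaddition between two unactivated cycloalkenes.

**Cyclobutene and ketal.** Cyclobutene 10 comes from vinyl triflate 9, which comes from triflate 8, and 8 from ketone 6 through enolate 7. The order matters. A cyclobutanone forms ketals at least as readily as a cyclohexanone, so the two carbonyls could not be told apart. The four-ring carbonyl is therefore converted to its enol triflate before the six-ring ketone is unveiled from the silyl enol ether.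

**Cyclohexane, C1–C12 and C8–C9.** Ketone 6 is cut into cyclobutenone 3 and silyloxydiene 5 by a Diels–Alder disconnection. The regiochemistry puts the oxygen on the future C10. A chiral Lewis acid sets C1 and C8, the only absolute stereochemical input of the route. Enone 3 comes from bromoketone 2 and acid 1; diene 5 comes from enone 4.

## Alternatives that were turned down

**Alternative 1: the cyclobutenone Diels–Alder as the central step.**
- Disconnection: the cyclohexane bonds C1–C12 and C8–C9, leaving cyclobutenone 3 and silyloxydiene A2, the trimethylsilyl analogue of 5.
- Forward key step: a chiral boron Lewis acid would combine the two into cis-fused ketone A1, with C1 and C8 set in absolute terms and the oxygen on the future C10.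
- For: it is catalytic, mild and regio-defined, and builds from two four-carbon pieces. On absolute stereocontrol no option is better, which is why the same reaction is kept as step 4 (as 6, the triisopropylsilyl form of A1).
- Against: as the centre of a plan it closes the one ring without strain and stops at A1. Rings B and C, five stereocentres and all the strain still lie ahead. Such a plan needs a second idea for the ladder, typically two successive cyclobutane annulations, each followed by removal of its activating group.
- Comparison: equal on enantiocontrol, weaker on the ladder. The chosen strategy adds to this chemistry the one step that makes both strained rings.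

**Alternative 2: ring contraction of a pyrrolidine by nitrogen deletion.**
- Disconnection: the outer rung C4–C5, leading back to the cis-fused secondary pyrrolidine A4, in which NH bridges the two CH2 groups on C3 and C6.
- Forward key step: oxidative N-amination of A4 with a hypervalent iodine reagent and an ammonia source, loss of both nitrogen atoms, and recombination of the two carbon radicals to give di-O-benzyl target A3.
- For: it is late-stage and convergent, with the chain and C10 already in place. The risky step creates no stereocentre, needs no ultraviolet light and has no competing diene photochemistry. On these points it is stronger than the chosen route.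
- Against: both radical centres are primary and unstabilised, unlike the benzylic or carbonyl-flanked radicals such contractions usually rely on. The 1,4-biradical also has an easy escape: cleavage of the C3–C6 bond opens ring B into two vinyl groups on ring A and releases a cyclobutane's worth of strain, whereas closure must build a bicyclo[2.2.0]hexane. The partition is biased toward fragmentation. The step also makes only ring C, and removing the benzyl groups from A3 by hydrogenolysis would expose the ladder to palladium.
- Comparison: the chosen strategy forms the same kind of bond in a concerted excited-state process with no such fragmentation partner, and it makes rings B and C together.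

**Alternative 3: zipper double [2+2] of a tethered bis-dienoate.**
- Disconnection: all four rungs C1–C8, C2–C7, C3–C6 and C4–C5, back to the acyclic all-E tetraene diester A6, whose two dienoate arms hang from a meso diol acetonide.
- Forward key step: irradiation (sensitised in solution or in an ordered crystal) would stack the arms and add them twice to give meso ladder diester A5.
- For: four bonds, four rings and six stereocentres in one operation from an olefination product. In bonds per step it is the strongest option.
- Against, selectivity: two photocycloadditions must each be suprafacial and parallel. Triplet dienes react through biradicals that lose alkene geometry and can close to vinylcyclobutanes, eight-membered rings or trans-fused products. A crystal that aligns this particular tether would have to be engineered.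
- Against, functionality: A5 carries two esters on C4/C5 that must be removed from the finished ladder, and two oxygens on C10/C11 where the target needs one carbon substituent. A5 is also meso, so the absolute configuration would have to be introduced afterwards by telling C10 from C11, remote from any handle.
- Comparison: the chosen route fixes the absolute configuration in its first ring-forming step and carries exactly one functional group at C10. Its light-driven step is unimolecular and concerted, so its outcome follows from orbital symmetry and ring geometry rather than from the packing of two chains.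

Key step: step 9

Assumption: the (R)-configured oxazaborolidinium ion is taken to expose the face of cyclobutenone 3 that leads to the (1R,6R) adduct 6; should the first run show the opposite sense, the (S)-configured catalyst is used with no other change.

## Route

Step 1
Reactants: 1 3-oxocyclobutane-1-carboxylic acid
Product: 2 3-bromocyclobutan-1-one
Conditions: HgO, Br2, MgSO4, CH2Cl2, reflux
Reagents that add atoms: bromine, BrBr
Why: Hunsdiecker-type bromodecarboxylation (mercury oxide variant): the acyl hypobromite fragments by a radical chain to the secondary cyclobutyl bromide, and the ketone is inert to these conditions.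

Step 2
Reactants: 2 3-bromocyclobutan-1-one
Product: 3 cyclobut-2-en-1-one
Conditions: n-Bu3N, neat, rt, reduced pressure, product collected in a cold trap
Reagents that add atoms: none
Why: Base-mediated β-elimination of HBr from a β-bromo ketone (E1cB); the volatile enone is removed as it forms and is kept cold in solution so that it does not polymerise.

Step 3
Reactants: 4 but-3-en-2-one
Product: 5 2-(triisopropylsilyloxy)buta-1,3-diene
Conditions: i-Pr3SiOTf, Et3N, Et2O, 0 °C → rt
Reagents that add atoms: triisopropylsilyl trifluoromethanesulfonate, CC(C)[Si](OS(=O)(=O)C(F)(F)F)(C(C)C)C(C)C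
Why: Soft enolisation and O-silylation of the methyl ketone give the 2-silyloxydiene; the bulky silyl group is chosen because its enol ethers should survive a Brønsted-acid-activated Lewis acid, chromatography and amide bases.

Step 4
Reactants: 3 cyclobut-2-en-1-one; 5 2-(triisopropylsilyloxy)buta-1,3-diene
Product: 6 (1R,6R)-3-(triisopropylsilyloxy)bicyclo[4.2.0]oct-3-en-7-one
Conditions: (R)-1-(2-methylphenyl)-3,3-diphenyltetrahydro-1H,3H-pyrrolo[1,2-c][1,3,2]oxazaborole (20 mol %), (CF3SO2)2NH (18 mol %), CH2Cl2, −78 °C
Reagents that add atoms: none
Why: Enantioselective Diels–Alder reaction of a strained cyclic enone under chiral oxazaborolidinium catalysis; the nucleophilic diene terminus next to the silyloxy carbon bonds to the enone β-carbon, which places oxygen on the future C10, suprafacial addition makes the ring fusion cis, and the catalyst face sets both stereocentres.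

Step 5
Reactants: 6 (1R,6R)-3-(triisopropylsilyloxy)bicyclo[4.2.0]oct-3-en-7-one
Product: 8 (1R,6R)-3-(triisopropylsilyloxy)bicyclo[4.2.0]octa-3,7-dien-7-yl trifluoromethanesulfonate, via lithium enolate 7 (not isolated)
Conditions: LiN(i-Pr)2, THF, −78 °C; then PhNTf2, −78 → 0 °C
Reagents that add atoms: N-phenylbis(trifluoromethanesulfonimide), O=S(=O)(N(c1ccccc1)S(=O)(=O)C(F)(F)F)C(F)(F)F
Why: Kinetic deprotonation at the C8 methylene, rather than at the ring-fusion methine C6, followed by O-triflation of the enolate; the silyl enol ether is inert to the amide base, and the four-ring carbonyl is masked before the six-ring ketone is unveiled.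

Step 6
Reactants: 8 (1R,6R)-3-(triisopropylsilyloxy)bicyclo[4.2.0]octa-3,7-dien-7-yl trifluoromethanesulfonate
Product: 9 (1R,6R)-spiro[bicyclo[4.2.0]oct-7-ene-3,2'-[1,3]dioxolan]-7-yl trifluoromethanesulfonate
Conditions: HOCH2CH2OH, TsOH·H2O (cat.), CH2Cl2, rt
Reagents that add atoms: ethane-1,2-diol, OCCO
Why: Acid-catalysed transketalisation: C-protonation of the silyl enol ether, capture of the oxocarbenium ion by the diol and loss of silanol give the dioxolane, while the vinyl triflate tolerates Brønsted acid and no stereocentre is α to the unveiled carbonyl carbon.

Step 7
Reactants: 9 (1R,6R)-spiro[bicyclo[4.2.0]oct-7-ene-3,2'-[1,3]dioxolan]-7-yl trifluoromethanesulfonate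
Product: 10 (1R,6S)-spiro[bicyclo[4.2.0]oct-7-ene-3,2'-[1,3]dioxolane]
Conditions: Pd(OAc)2 (5 mol %), PPh3, n-Bu3N, HCO2H, DMF, 60 °C
Reagents that add atoms: none
Why: Palladium-catalysed formate reduction of an enol triflate: oxidative addition to zerovalent palladium, formate exchange, decarboxylation to the palladium hydride and reductive elimination give the cyclobutene; the ketal is safe in the amine-buffered medium.

Step 8
Reactants: 10 (1R,6S)-spiro[bicyclo[4.2.0]oct-7-ene-3,2'-[1,3]dioxolane]; 11 2H-pyran-2-one
Product: 13 cis-anti-cis tricyclo[6.4.0.0(2,7)]dodeca-3,5-dien-10-one ethylene ketal, via bridged lactone 12 (not isolated)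
Conditions: 11 (5 equiv), BHT (cat.), PhMe, 130 °C, sealed tube
Reagents that add atoms: none
Why: Diels–Alder addition of the electron-poor pyrone diene to the strained cyclobutene on its convex face, anti to the cyclohexane, followed by retro-[4+2] loss of CO2 from the bridged lactone; exo attack sets C2 and C7 cis to each other and anti to the cyclohexane, and all regio- and endo/exo isomers of 12 converge on 13.

Step 9
Reactants: 13 cis-anti-cis tricyclo[6.4.0.0(2,7)]dodeca-3,5-dien-10-one ethylene ketal
Product: 14 tetracyclo[6.4.0.0(2,7).0(3,6)]dodec-4-en-10-one ethylene ketal (all fusions cis and successive rings anti)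
Conditions: hν (254 nm, low-pressure Hg lamp, quartz), degassed pentane (5 mM), −20 °C
Reagents that add atoms: none
Why: Direct excitation of the s-cis diene to its singlet ππ* state should trigger the photochemically allowed disrotatory 4π electrocyclisation, which bonds the diene termini C3 and C6. The closest known reaction type is the photoisomerisation of cis-5,6-ring-fused cyclohexa-1,3-dienes (bicyclo[4.2.0]octa-2,4-dienes, cis-dihydrophthalic anhydride) to bicyclo[2.2.0]hex-2-enes. Ring C (C3, C4, C5, C6) closes as the electrocyclic four-membered ring itself, and ring B (C2, C3, C6, C7) closes as what remains of the six-membered ring once the transannular bond cuts it. The new stereocentres C3 and C6 are necessarily cis to each other, because disrotation delivers both hydrogens to the same face. Their relation to ring A is set by C2 and C7: the C4=C5 unit folds toward the open face that carries H-2 and H-7, away from ring A, which gives the anti ladder. The step needs chemoselectivity against the competing excited-state conrotatory 6π opening; the cis-fused ring A secures it, because that opening would place a trans double bond in an eight-membered ring. It also needs anti over syn selectivity, which the bent shape of the cis-fused bicyclo[4.2.0]octadiene provides, since syn folding would drive the diene into ring A. Low temperature keeps 13 from equilibrating thermally with its cyclooctatriene valence isomer, high dilution suppresses dimerisation, and the product no longer absorbs at the irradiation wavelength.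

Step 10
Reactants: 14 tetracyclo[6.4.0.0(2,7).0(3,6)]dodec-4-en-10-one ethylene ketal
Product: 15 tetracyclo[6.4.0.0(2,7).0(3,6)]dodecan-10-one ethylene ketal
Conditions: 2-O2NC6H4SO2NHNH2, Et3N, CH2Cl2, rt
Reagents that add atoms: none
Why: Diimide reduction: concerted syn transfer of H2 to the strained cis-disubstituted cyclobutene, which is fast for strained alkenes and involves no metal surface that could cleave the strained σ bonds; no stereocentre is formed.

Step 11
Reactants: 15 tetracyclo[6.4.0.0(2,7).0(3,6)]dodecan-10-one ethylene ketal
Product: 16 tetracyclo[6.4.0.0(2,7).0(3,6)]dodecan-10-one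
Conditions: 1 M HCl, THF, rt
Reagents that add atoms: water, O
Why: Acid-catalysed ketal hydrolysis; the saturated ladder offers no π bond or basic site to dilute acid, and both α-carbons of the ketone are methylenes, so no stereocentre can epimerise.

Step 12
Reactants: 17 cis-2-phenyl-1,3-dioxan-5-ol; 18 1,8-dibromooctane
Product: 19 cis-5-(8-bromooctyloxy)-2-phenyl-1,3-dioxane
Conditions: NaH, DMF, 0 °C → rt, 18 (4 equiv)
Reagents that add atoms: none
Why: Williamson ether synthesis on a primary bromide; the excess of dibromide suppresses double alkylation and the benzylidene acetal is stable to base.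

Step 13
Reactants: 19 cis-5-(8-bromooctyloxy)-2-phenyl-1,3-dioxane
Product: 20 [8-(cis-2-phenyl-1,3-dioxan-5-yloxy)octyl]triphenylphosphonium bromide
Conditions: PPh3, MeCN, 80 °C
Reagents that add atoms: triphenylphosphine, c1ccccc1P(c1ccccc1)c1ccccc1
Why: SN2 quaternisation of the phosphine by the primary alkyl bromide; the neutral conditions leave the acetal intact.

Step 14
Reactants: 20 [8-(cis-2-phenyl-1,3-dioxan-5-yloxy)octyl]triphenylphosphonium bromide; 16 tetracyclo[6.4.0.0(2,7).0(3,6)]dodecan-10-one
Product: 22 10-[8-(cis-2-phenyl-1,3-dioxan-5-yloxy)octylidene]tetracyclo[6.4.0.0(2,7).0(3,6)]dodecane (E/Z mixture), via phosphorus ylide 21 (not isolated)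
Conditions: NaN(SiMe3)2, THF, 0 °C; then 16, 0 °C → rt
Reagents that add atoms: none
Why: Wittig olefination of a cyclohexanone by a non-stabilised ylide under salt-free conditions; the geometry of the exocyclic alkene is irrelevant because the next step removes it.

Step 15
Reactants: 22 10-[8-(cis-2-phenyl-1,3-dioxan-5-yloxy)octylidene]tetracyclo[6.4.0.0(2,7).0(3,6)]dodecane
Product: 23 cis-5-[8-(tetracyclo[6.4.0.0(2,7).0(3,6)]dodecan-10-yl)octyloxy]-2-phenyl-1,3-dioxane (chain at C10 cis to the ladder)
Conditions: H2 (1 atm), [Ir(cod)(PCy3)(py)]PF6 (5 mol %), CH2Cl2, rt
Reagents that add atoms: none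
Why: Homogeneous hydrogenation of a trisubstituted alkene by a cationic iridium catalyst; syn addition of H2 from the convex face, that of H-1 and H-8, sets C10, because in either chair the ladder bonds C8–C7 and C1–C2 screen the other face, most strongly when C8–C7 is axial and 1,3 to C10.

Step 16
Reactants: 23 cis-5-[8-(tetracyclo[6.4.0.0(2,7).0(3,6)]dodecan-10-yl)octyloxy]-2-phenyl-1,3-dioxane
Product: 24 2-[8-(tetracyclo[6.4.0.0(2,7).0(3,6)]dodecan-10-yl)octyloxy]propane-1,3-diol (CNP0193334.1)
Conditions: AcOH/H2O (4:1), 45 °C
Reagents that add atoms: none
Why: Acid hydrolysis of the benzylidene acetal releases the 1,3-diol; the dialkyl ether and the saturated ladder are stable to warm aqueous acetic acid.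

## Compound list

1 | 3-oxocyclobutane-1-carboxylic acid | OC(=O)C1CC(=O)C1 | starting material
2 | 3-bromocyclobutan-1-one | BrC1CC(=O)C1 | intermediate
3 | cyclobut-2-en-1-one | O=C1C=CC1 | intermediate
4 | but-3-en-2-one | CC(=O)C=C | starting material
5 | 2-(triisopropylsilyloxy)buta-1,3-diene | C=CC(=C)O[Si](C(C)C)(C(C)C)C(C)C | intermediate
6 | (1R,6R)-3-(triisopropylsilyloxy)bicyclo[4.2.0]oct-3-en-7-one, cis-fused | CC(C)[Si](C(C)C)(C(C)C)OC1=CC[C@@H]2[C@H](C1)CC2=O | intermediate
7 | lithium enolate of 6 (enolate double bond C7=C8) | CC(C)[Si](C(C)C)(C(C)C)OC1=CC[C@@H]2[C@H](C1)C=C2[O-].[Li+] | intermediate (not isolated)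
8 | (1R,6R)-3-(triisopropylsilyloxy)bicyclo[4.2.0]octa-3,7-dien-7-yl trifluoromethanesulfonate | CC(C)[Si](C(C)C)(C(C)C)OC1=CC[C@@H]2[C@H](C1)C=C2OS(=O)(=O)C(F)(F)F | intermediate
9 | (1R,6R)-spiro[bicyclo[4.2.0]oct-7-ene-3,2'-[1,3]dioxolan]-7-yl trifluoromethanesulfonate | C12(OCCO1)CC[C@@H]3[C@H](C2)C=C3OS(=O)(=O)C(F)(F)F | intermediate
10 | (1R,6S)-spiro[bicyclo[4.2.0]oct-7-ene-3,2'-[1,3]dioxolane], cis-fused cyclobutene ketal | C12(OCCO1)CC[C@@H]3[C@H](C2)C=C3 | intermediate
11 | 2H-pyran-2-one | O=C1C=CC=CO1 | starting material
12 | bridged lactone, the [4+2] adduct of 10 and 11 (2-oxabicyclo[2.2.2]oct-5-en-3-one fused on the convex face of the cyclobutane; mixture of regio- and endo/exo isomers, one regioisomer drawn with the bridgehead configuration left open) | C12(OCCO1)CC[C@@H]3[C@H](C2)[C@H]2C4C=CC(OC4=O)[C@@H]32 | intermediate (not isolated)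
13 | cis-anti-cis tricyclo[6.4.0.0(2,7)]dodeca-3,5-dien-10-one ethylene ketal (absolute configuration as in the SMILES) | C12(OCCO1)CC[C@@H]3[C@H](C2)[C@H]2C=CC=C[C@@H]32 | intermediate
14 | tetracyclo[6.4.0.0(2,7).0(3,6)]dodec-4-en-10-one ethylene ketal, all fusions cis, successive rings anti | C12(OCCO1)CC[C@@H]3[C@H](C2)[C@H]2[C@@H]4C=C[C@@H]4[C@@H]32 | intermediate
15 | tetracyclo[6.4.0.0(2,7).0(3,6)]dodecan-10-one ethylene ketal, same configuration | C12(OCCO1)CC[C@@H]3[C@H](C2)[C@H]2[C@@H]4CC[C@@H]4[C@@H]32 | intermediate
16 | tetracyclo[6.4.0.0(2,7).0(3,6)]dodecan-10-one, same configuration | O=C1CC[C@@H]2[C@H](C1)[C@H]1[C@@H]3CC[C@@H]3[C@@H]21 | intermediate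
17 | cis-2-phenyl-1,3-dioxan-5-ol (1,3-O-benzylidene glycerol) | O[C@H]1CO[C@@H](c2ccccc2)OC1 | starting material
18 | 1,8-dibromooctane | BrCCCCCCCCBr | starting material
19 | cis-5-(8-bromooctyloxy)-2-phenyl-1,3-dioxane | BrCCCCCCCCO[C@H]1CO[C@@H](c2ccccc2)OC1 | intermediate
20 | [8-(cis-2-phenyl-1,3-dioxan-5-yloxy)octyl]triphenylphosphonium bromide | [Br-].c1ccccc1[P+](c1ccccc1)(c1ccccc1)CCCCCCCCO[C@H]1CO[C@@H](c2ccccc2)OC1 | intermediate
21 | phosphorus ylide of 20 | c1ccccc1P(c1ccccc1)(c1ccccc1)=CCCCCCCCO[C@H]1CO[C@@H](c2ccccc2)OC1 | intermediate (not isolated)
22 | 10-[8-(cis-2-phenyl-1,3-dioxan-5-yloxy)octylidene]tetracyclo[6.4.0.0(2,7).0(3,6)]dodecane, E/Z mixture at the exocyclic alkene | C(CCCCCCCO[C@H]1CO[C@@H](c2ccccc2)OC1)=C1CC[C@@H]2[C@H](C1)[C@H]1[C@@H]3CC[C@@H]3[C@@H]21 | intermediate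
23 | cis-5-[8-(tetracyclo[6.4.0.0(2,7).0(3,6)]dodecan-10-yl)octyloxy]-2-phenyl-1,3-dioxane, chain at C10 cis to the ladder | O([C@H]1CO[C@@H](c2ccccc2)OC1)CCCCCCCC[C@H]1CC[C@@H]2[C@H](C1)[C@H]1[C@@H]3CC[C@@H]3[C@@H]21 | intermediate
24 | 2-[8-(tetracyclo[6.4.0.0(2,7).0(3,6)]dodecan-10-yl)octyloxy]propane-1,3-diol, CNP0193334.1 | OCC(CO)OCCCCCCCC[C@H]1CC[C@@H]2[C@H](C1)[C@H]1[C@@H]3CC[C@@H]3[C@@H]21 | target

## Step count and least certain steps

Total step count: 16.
Longest linear sequence: 13 steps (steps 1, 2, 4–11, 14–16, from acid 1). Step 3 and steps 12–13 are side branches.

**Step 9 (key step).** The excited diene may partition into conrotatory ring opening. Any cyclooctatriene valence isomer formed thermally before or during irradiation may also absorb and feed triene photochemistry. Both would cost material and give isomeric hydrocarbons that are hard to separate. Folding toward ring A would give the syn ladder.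

Fallback, from cyclobutene ketal 10 to ladder ketal 15, building ring B by a [2+2] and ring C by ring contraction:
- Enone–alkene photocycloaddition of 10 with cyclopent-2-enone (hν above 300 nm, CH2Cl2, −40 °C) on the convex face should give the cis-anti-cis cyclopentanone photoadduct F1; its regioisomers converge later.
- The kinetic enolate of F1 (LiN(SiMe3)2, CF3CO2CH2CF3) gives the α-trifluoroacetyl ketone F2 (not isolated), which undergoes deacylative diazo transfer (MeSO2N3, Et3N) to the α-diazoketone F3.
- Photochemical Wolff rearrangement of F3 in aqueous THF contracts the five-membered ring to the cyclobutanecarboxylic acid F4.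
- Barton decarboxylation of F4 through its N-acyloxypyridine-2-thione F5 (not isolated; t-BuSH, visible light) removes the carboxyl group and rejoins the route at 15.

**Step 8.** The parent pyrone may add too slowly to an unactivated cyclobutene. The temperature then needed would let diene 13 equilibrate with its cyclooctatriene valence isomer, undergo 1,5-hydrogen shifts that erase the C1/C8 configuration, or add a second dienophile.

Fallback, from 10 to lactone 12, separating cycloaddition from extrusion:
- 3,5-Dibromo-2H-pyran-2-one, a more reactive ambiphilic diene, should add to 10 below 100 °C (PhMe, 90 °C) to give the isolable dibromo bridged lactone F6.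
- Radical debromination of F6 (n-Bu3SnH, AIBN, PhH, 80 °C) gives lactone 12, now isolated.
- A short thermolysis of 12 (PhMe, 140 °C, flow reactor, short residence time) delivers 13.

**Step 4.** The small and very reactive cyclobutenone may give insufficient facial discrimination. An uncatalysed background reaction, polymerisation of 3, or protodesilylation of the enol ether by the acidic catalyst are further risks.

Fallback, from 3 and 5 to 6, replacing catalysis by resolution: a ZnCl2-promoted cycloaddition (CH2Cl2, −40 °C) gives racemic 6. Preparative chromatography on a chiral stationary phase separates 6 from its (1S,6S) enantiomer F7, which is discarded. The route continues from 6.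

**Step 15.** Facial selectivity at the exocyclic alkene may be modest, and catalyst-induced migration of the double bond into the ring before reduction would weaken the bias. Adventitious acid from the cationic catalyst could also loosen the acetal.

Fallback, from ketone 16 to 23, setting C10 by hydroboration:
- Wittig methylenation of 16 (Ph3PCH3Br, KOt-Bu, THF) gives the 10-methylene ladder F8.
- Hydroboration of F8 with 9-borabicyclo[3.3.1]nonane (THF, rt) places boron on the terminal carbon and delivers hydrogen to C10 from the convex face, giving the B-alkyl borane F9 (not isolated). The reagent is bulky and the 1,1-disubstituted alkene cannot isomerise.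
- Alkyl–alkyl Suzuki–Miyaura coupling of F9 with cis-5-(7-bromoheptyloxy)-2-phenyl-1,3-dioxane F10 (made from 17 and 1,7-dibromoheptane as in step 12; Pd(OAc)2, PCy3, K3PO4·H2O, THF, rt) gives 23.

## Further compounds

F1 | step 9 | cis-anti-cis cyclopentanone photoadduct of 10 and cyclopent-2-enone (one regioisomer drawn) | C12(OCCO1)CC[C@@H]3[C@H](C2)[C@H]2[C@@H]4C(=O)CC[C@@H]4[C@@H]32
F2 | step 9 | α-trifluoroacetyl ketone derived from F1 | C12(OCCO1)CC[C@@H]3[C@H](C2)[C@H]2[C@@H]4C(=O)C(C(=O)C(F)(F)F)C[C@@H]4[C@@H]32
F3 | step 9 | α-diazoketone derived from F1 | C12(OCCO1)CC[C@@H]3[C@H](C2)[C@H]2[C@@H]4C(=O)C(=[N+]=[N-])C[C@@H]4[C@@H]32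
F4 | step 9 | ring-contracted ladder carboxylic acid (carboxyl on C4, configuration there open) | C12(OCCO1)CC[C@@H]3[C@H](C2)[C@H]2[C@@H]4C(C(=O)O)C[C@@H]4[C@@H]32
F5 | step 9 | N-acyloxypyridine-2-thione (Barton ester) of F4 | C12(OCCO1)CC[C@@H]3[C@H](C2)[C@H]2[C@@H]4C(C(=O)ON5C=CC=CC5=S)C[C@@H]4[C@@H]32
F6 | step 8 | dibromo bridged lactone from 10 and 3,5-dibromo-2H-pyran-2-one (one regioisomer drawn, bridgehead configuration open) | C12(OCCO1)CC[C@@H]3[C@H](C2)[C@H]2C4(Br)C=C(Br)C(OC4=O)[C@@H]32
F7 | step 4 | (1S,6S)-3-(triisopropylsilyloxy)bicyclo[4.2.0]oct-3-en-7-one, the enantiomer of 6 | CC(C)[Si](C(C)C)(C(C)C)OC1=CC[C@H]2[C@@H](C1)CC2=O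
F8 | step 15 | 10-methylenetetracyclo[6.4.0.0(2,7).0(3,6)]dodecane | C=C1CC[C@@H]2[C@H](C1)[C@H]1[C@@H]3CC[C@@H]3[C@@H]21
F9 | step 15 | 9-[(tetracyclo[6.4.0.0(2,7).0(3,6)]dodecan-10-yl)methyl]-9-borabicyclo[3.3.1]nonane, C10 as in the target | C(B1C2CCCC1CCC2)[C@H]1CC[C@@H]2[C@H](C1)[C@H]1[C@@H]3CC[C@@H]3[C@@H]21
F10 | step 15 | cis-5-(7-bromoheptyloxy)-2-phenyl-1,3-dioxane | BrCCCCCCCO[C@H]1CO[C@@H](c2ccccc2)OC1
A1 | alternative 1 | 3-(trimethylsilyloxy)bicyclo[4.2.0]oct-3-en-7-one | C[Si](C)(C)OC1=CC[C@@H]2[C@H](C1)CC2=O
A2 | alternative 1 | 2-(trimethylsilyloxy)buta-1,3-diene | C=CC(=C)O[Si](C)(C)C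
A3 | alternative 2 | di-O-benzyl target | c1ccccc1COCC(COCc1ccccc1)OCCCCCCCC[C@H]1CC[C@@H]2[C@H](C1)[C@H]1[C@@H]3CC[C@@H]3[C@@H]21
A4 | alternative 2 | cis-fused secondary pyrrolidine precursor (NH bridging the CH2 groups on C3 and C6) | c1ccccc1COCC(COCc1ccccc1)OCCCCCCCC[C@H]1CC[C@@H]2[C@H](C1)[C@H]1[C@@H]3CNC[C@@H]3[C@@H]21
A5 | alternative 3 | meso tetracyclic ladder diester acetonide | CC1(C)O[C@@H]2[C@H](O1)C[C@@H]3[C@H](C2)[C@H]2[C@@H]4[C@@H](C(=O)OCC)[C@@H](C(=O)OCC)[C@@H]4[C@@H]32
A6 | alternative 3 | acyclic all-E tetraene diester on a meso diol acetonide | CCOC(=O)/C=C/C=C/C[C@@H]1OC(C)(C)O[C@@H]1C/C=C/C=C/C(=O)OCC
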